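## Retrosynthetic overview

1. The target comes from its acetonide tris(triethylsilyl) ether by one acidic deprotection. That precursor is cut at the C13–C1′ bond (internal alkene carbon to allylic carbinol carbon) into an 18-carbon 2-iodo-1-alkene and a 7-carbon dioxolanyl radical, released from an N-acyloxyphthalimide, in a nickel-catalysed decarboxylative alkenylation.
2. Enabling feature: the 2,2-dimethyl-1,3-dioxolane ring of the radical precursor. Its C4 (future C1′) carries the CO2–N(phthaloyl) group and its C5 (future C2′) carries C5 of the butenolide. The C4 radical is configurationally labile and is captured anti to the C5 substituent, so the cis ester, or any C4 epimer mixture, converges on the trans-dioxolane, which is the required syn-1′,2′-diol.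
3. Alkenyl iodide: rings A and B are taken intact from (+)-larixol. The side chain is degraded to a methyl ketone, the 4α-methyl (C18) is oxidised under direction of the 6α-hydroxyl, an 8α,17-oxirane supplies the 8α-OH/8β-Me centre, and the ketone is converted via the alkyne into the 2-iodo-1-alkene.
4. Radical precursor: the butenolide ring is taken from 4-methylfuran-2(5H)-one. A vinylogous Mukaiyama aldol reaction with (R)-glyceraldehyde acetonide sets the two stereocentres that are kept (butenolide C5 and C2′). The glyceraldehyde centre (future C1′) serves as controller and is then erased and reset in the key step.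
5. Order of ring events: rings A/B and the butenolide are bought. Temporary rings are the oxirane (step 2) and the tetrahydrofuran (step 3, oxidised to a γ-lactone in step 4), both opened in step 6, and the control dioxolane (closed in step 13, removed in step 18).

Key step: step 17

Assumption: (+)-larixol and (R)-glyceraldehyde acetonide are taken as purchasable; labdane numbering is used for the decalin half (C13 = internal alkene carbon, C16 = methylidene carbon, C18 = the carbon on the α face of C4), and the two diol carbons are called C1′ and C2′.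

## Route

Step 1
Reactants: 1 (+)-larixol
Product: 2 6α-hydroxy-14,15-dinorlabd-8(17)-en-13-one
Conditions: KMnO4, BnEt3NCl, CH2Cl2/H2O, 0 °C → rt
Reagents that add atoms: none
Why: Permanganate oxidative cleavage, in which the unhindered vinyl group of the tertiary allylic alcohol is dihydroxylated and cleaved down to the C13 methyl ketone (the established side-chain degradation of 13-hydroxylabd-14-enes), while the hindered 8(17)-methylidene and the 6α-hydroxyl are expected to survive under phase-transfer control and no ring stereocentre is touched.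

Step 2
Reactants: 2 6α-hydroxy-14,15-dinorlabd-8(17)-en-13-one
Product: 3 8α,17-epoxy-6α-hydroxy-14,15-dinorlabdan-13-one
Conditions: mCPBA, NaHCO3, CH2Cl2, 0 °C
Reagents that add atoms: 3-chloroperbenzoic acid, OOC(=O)c1cccc(Cl)c1
Why: Prilezhaev epoxidation of the exocyclic 1,1-disubstituted alkene, the peracid approaching the α face (equatorial attack, anti to the axial C10 methyl and assisted by hydrogen bonding to the 6α-hydroxyl), which sets C8 with its oxygen α.

Step 3
Reactants: 3 8α,17-epoxy-6α-hydroxy-14,15-dinorlabdan-13-one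
Product: 4 6α,18:8α,17-diepoxy-14,15-dinorlabdan-13-one
Conditions: PhI(OAc)2, I2, cyclohexane, hν (visible light), 40 °C
Reagents that add atoms: none
Why: Suárez hypoiodite reaction (remote functionalisation by an alkoxyl radical), in which the 6α-alkoxyl radical abstracts a hydrogen from the 4α-methyl group (C18) through a six-membered transition state, possible because the equatorial 6α-oxygen and the equatorial 4α-methyl stand in a peri-like syn-pentane relationship, and iodine transfer followed by displacement by the hydroxyl closes the tetrahydrofuran; C4 becomes a stereocentre with the oxygenated carbon α because only that methyl is within reach.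

Step 4
Reactants: 4 6α,18:8α,17-diepoxy-14,15-dinorlabdan-13-one
Product: 5 8α,17-epoxy-13-oxo-14,15-dinorlabdan-18,6α-olide
Conditions: RuCl3·xH2O (5 mol %), NaIO4, CCl4/MeCN/pH 7 phosphate buffer, rt
Reagents that add atoms: sodium periodate, [Na+].[O-]I(=O)(=O)=O (terminal oxidant; the oxygen is delivered through RuO4)
Why: RuO4-mediated oxidation of a cyclic ether to a lactone, which should take place at the α-methylene C18 in preference to the α-methine C6 as in the conversion of 2-alkyltetrahydrofurans into γ-lactones, the buffer protecting the oxirane and no stereocentre being changed.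

Step 5
Reactants: 5 8α,17-epoxy-13-oxo-14,15-dinorlabdan-18,6α-olide
Product: 7 8α,17-epoxy-14,15-dinorlabd-13(16)-yn-18,6α-olide, via enol triflate 6 (not isolated)
Conditions: LiN(i-Pr)2, THF, −78 °C; PhNTf2; then LiN(i-Pr)2 (2.5 equiv), −78 °C; aq. NH4Cl
Reagents that add atoms: N-phenylbis(trifluoromethanesulfonimide), O=S(=O)(N(c1ccccc1)S(=O)(=O)C(F)(F)F)C(F)(F)F (its triflyl group is carried by 6 only; no heavy atom is added to 7)
Why: Kinetic deprotonation of the methyl group of the methyl ketone and O-triflation give the terminal enol triflate, from which the amide base eliminates triflic acid at −78 °C to give the terminal alkyne (methyl ketone to alkyne conversion through an enol sulfonate), the lactone having no α-hydrogen and the oxirane being expected to tolerate the base at this temperature.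

Step 6
Reactants: 7 8α,17-epoxy-14,15-dinorlabd-13(16)-yn-18,6α-olide
Product: 8 14,15-dinorlabd-13(16)-yne-6α,8α,18-triol
Conditions: LiAlH4, THF, 0 → 40 °C; H2O, aq. NaOH
Reagents that add atoms: none
Why: Hydride reduction in which LiAlH4 reduces the lactone to the 6α,18-diol (the C6–O bond is kept, so C6 is unchanged) and opens the spiro-oxirane at the primary carbon C17, which leaves the C8–O bond in place and so gives the 8α-hydroxyl and the 8β-methyl group, while the isolated terminal alkyne is not reduced.

Step 7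
Reactants: 8 14,15-dinorlabd-13(16)-yne-6α,8α,18-triol
Product: 9 6α,8α,18-tris(triethylsilyloxy)-14,15-dinorlabd-13(16)-yne
Conditions: Et3SiOTf, 2,6-lutidine, CH2Cl2, −78 → 0 °C
Reagents that add atoms: triethylsilyl trifluoromethanesulfonate, CC[Si](CC)(CC)OS(=O)(=O)C(F)(F)F
Why: Silylation with a silyl triflate and a hindered pyridine base, reactive enough to protect the primary, the secondary and the tertiary hydroxyl so that the aluminium hydride of the next step meets no O–H group.

Step 8
Reactants: 9 6α,8α,18-tris(triethylsilyloxy)-14,15-dinorlabd-13(16)-yne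
Product: 11 13-iodo-6α,8α,18-tris(triethylsilyloxy)-14,15-dinorlabd-13(16)-ene, via alkenylalane 10 (not isolated)
Conditions: Ni(dppp)Cl2 (3 mol %), i-Bu2AlH, THF, 0 °C → rt; then I2, THF, −78 → 0 °C; aq. Na2S2O3, aq. potassium sodium tartrate
Reagents that add atoms: diisobutylaluminium hydride, CC(C)C[AlH]CC(C)C (its aluminium is carried by 10 only); iodine, [I][I]
Why: Nickel-catalysed Markovnikov (α-selective) hydroalumination of a terminal alkyne, in which the bidentate phosphine directs aluminium to the internal carbon and hydrogen to the terminus by syn addition, followed by iodinolysis of the C–Al bond to give the 2-iodo-1-alkene; no stereocentre is involved.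

Step 9
Reactants: 12 4-methylfuran-2(5H)-one
Product: 13 tert-butyldimethyl[(4-methylfuran-2-yl)oxy]silane
Conditions: t-BuMe2SiOTf, Et3N, CH2Cl2, 0 °C
Reagents that add atoms: tert-butyldimethylsilyl trifluoromethanesulfonate, CC(C)(C)[Si](C)(C)OS(=O)(=O)C(F)(F)F
Why: Soft enolisation and O-silylation of the butenolide at C5 give the aromatic 2-silyloxyfuran, the nucleophile of the vinylogous aldol reaction.

Step 10
Reactants: 13 tert-butyldimethyl[(4-methylfuran-2-yl)oxy]silane; 14 (R)-2,2-dimethyl-1,3-dioxolane-4-carbaldehyde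
Product: 15 (5R)-5-{(S)-[(4R)-2,2-dimethyl-1,3-dioxolan-4-yl](hydroxy)methyl}-4-methylfuran-2(5H)-one
Conditions: BF3·OEt2, CH2Cl2, −78 °C; aq. NaHCO3
Reagents that add atoms: none
Why: Vinylogous Mukaiyama aldol reaction, in which the silyloxyfuran attacks the BF3-activated aldehyde through its C5 in an open transition state that gives the threo relationship between the new ring stereocentre (butenolide C5, R) and the new carbinol carbon, while Felkin–Anh attack anti to the α-oxygen of the aldehyde gives the erythro relationship between the carbinol and the dioxolane carbon, the D-arabino outcome known for this aldehyde with 2-silyloxyfurans.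

Step 11
Reactants: 15 (5R)-5-{(S)-[(4R)-2,2-dimethyl-1,3-dioxolan-4-yl](hydroxy)methyl}-4-methylfuran-2(5H)-one
Product: 16 (5R)-4-methyl-5-[(1R,2R)-1,2,3-trihydroxypropyl]furan-2(5H)-one
Conditions: AcOH/H2O (4:1), 40 °C
Reagents that add atoms: none
Why: Acid-catalysed hydrolysis of the terminal isopropylidene acetal (acetal deprotection), which leaves the butenolide and all stereocentres untouched.

Step 12
Reactants: 16 (5R)-4-methyl-5-[(1R,2R)-1,2,3-trihydroxypropyl]furan-2(5H)-one
Product: 17 (5R)-5-[(1R,2R)-3-(tert-butyldimethylsilyloxy)-1,2-dihydroxypropyl]-4-methylfuran-2(5H)-one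
Conditions: t-BuMe2SiCl, imidazole, DMF, 0 °C
Reagents that add atoms: tert-butyldimethylsilyl chloride, CC(C)(C)[Si](C)(C)Cl
Why: Selective silylation of the primary hydroxyl in the presence of two hindered secondary ones (steric differentiation).

Step 13
Reactants: 17 (5R)-5-[(1R,2R)-3-(tert-butyldimethylsilyloxy)-1,2-dihydroxypropyl]-4-methylfuran-2(5H)-one
Product: 18 (5R)-5-[(4S,5R)-5-{[(tert-butyldimethylsilyl)oxy]methyl}-2,2-dimethyl-1,3-dioxolan-4-yl]-4-methylfuran-2(5H)-one
Conditions: 2,2-dimethoxypropane, PPTS, CH2Cl2, rt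
Reagents that add atoms: 2,2-dimethoxypropane, COC(C)(C)OC
Why: Acetalisation (acetonide formation) of the erythro 1,2-diol gives the cis-4,5-disubstituted 1,3-dioxolane, the ring that will control the facial selectivity of the key step; no stereocentre is changed.

Step 14
Reactants: 18 (5R)-5-[(4S,5R)-5-{[(tert-butyldimethylsilyl)oxy]methyl}-2,2-dimethyl-1,3-dioxolan-4-yl]-4-methylfuran-2(5H)-one
Product: 19 (5R)-5-[(4S,5R)-5-(hydroxymethyl)-2,2-dimethyl-1,3-dioxolan-4-yl]-4-methylfuran-2(5H)-one
Conditions: HF·pyridine, pyridine/THF, 0 °C → rt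
Reagents that add atoms: none
Why: Fluoride-mediated desilylation under acidic buffering, chosen so that the base-sensitive γ-position of the butenolide is not epimerised and the acetonide is kept.

Step 15
Reactants: 19 (5R)-5-[(4S,5R)-5-(hydroxymethyl)-2,2-dimethyl-1,3-dioxolan-4-yl]-4-methylfuran-2(5H)-one
Product: 20 (4S,5S)-2,2-dimethyl-5-[(2R)-3-methyl-5-oxo-2,5-dihydrofuran-2-yl]-1,3-dioxolane-4-carboxylic acid
Conditions: TEMPO (20 mol %), PhI(OAc)2, MeCN/H2O (1:1), rt
Reagents that add atoms: water, O
Why: Oxoammonium (TEMPO)-catalysed oxidation of the primary alcohol to the carboxylic acid with PhI(OAc)2 as terminal oxidant in aqueous acetonitrile, conditions that leave the acetonide and the butenolide intact, the configuration at C4 of the dioxolane being of no consequence for what follows.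

Step 16
Reactants: 20 (4S,5S)-2,2-dimethyl-5-[(2R)-3-methyl-5-oxo-2,5-dihydrofuran-2-yl]-1,3-dioxolane-4-carboxylic acid
Product: 21 1,3-dioxoisoindolin-2-yl (4S,5S)-2,2-dimethyl-5-[(2R)-3-methyl-5-oxo-2,5-dihydrofuran-2-yl]-1,3-dioxolane-4-carboxylate
Conditions: N-hydroxyphthalimide, N,N′-diisopropylcarbodiimide, DMAP (cat.), CH2Cl2, 0 °C → rt
Reagents that add atoms: N-hydroxyphthalimide, O=C1c2ccccc2C(=O)N1O
Why: Steglich-type esterification with N-hydroxyphthalimide gives the redox-active ester, and any epimerisation α to the activated carbonyl is harmless because this centre is erased in step 17.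

Step 17
Reactants: 11 13-iodo-6α,8α,18-tris(triethylsilyloxy)-14,15-dinorlabd-13(16)-ene; 21 1,3-dioxoisoindolin-2-yl (4S,5S)-2,2-dimethyl-5-[(2R)-3-methyl-5-oxo-2,5-dihydrofuran-2-yl]-1,3-dioxolane-4-carboxylate (2 equiv)
Product: 22 13-{(4S,5R)-2,2-dimethyl-5-[(2R)-3-methyl-5-oxo-2,5-dihydrofuran-2-yl]-1,3-dioxolan-4-yl}-6α,8α,18-tris(triethylsilyloxy)-14,15-dinorlabd-13(16)-ene
Conditions: NiCl2·6H2O (20 mol %), 2,2′-bipyridine (20 mol %), AgNO3 (30 mol %), LiCl, DMF/THF, Mg anode, reticulated vitreous carbon cathode, constant current, rt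
Reagents that add atoms: none
Why: At the silver-modified cathode a low-valent nickel–bipyridine species transfers one electron to the N-acyloxyphthalimide 21, which fragments with loss of CO2 and phthalimide anion to the C4 radical of the 1,3-dioxolane, while oxidative addition of the C–I bond of 11 gives an alkenylnickel species that captures this radical and, from trivalent nickel, reductively eliminates to form the C13–C1′ bond. The closest known reaction type is the nickel-catalysed decarboxylative alkenylation of redox-active esters (with alkenylzinc reagents or, electroreductively, with alkenyl halides), in which dioxolane-4-carboxylates of the tartaric acid type are established radical precursors that couple trans to the neighbouring ring substituent. No ring is closed in this step. The one new stereocentre, C1′ (C4 of the dioxolane), is controlled by the adjacent ring stereocentre C5: the α-oxy radical is configurationally labile, nickel approaches the face anti to the butenolide on C5 and the stereoretentive reductive elimination gives the trans-4,5-disubstituted dioxolane, that is the syn (1′S,2′R) diol, so that the cis ester 21 and any C4 epimer formed in steps 15 and 16 converge on the same product. The step needs facial (trans over cis) selectivity, cross-coupling in preference to hydrogen abstraction or dimerisation of either partner, and chemoselectivity for the C–I bond and the activated ester over the butenolide; these are secured by the bulk of the C5 substituent next to the radical centre, by the nucleophilic character of the α-oxy radical towards the alkenylnickel species together with an excess of 21, and by the mild potential, at which the β,β-disubstituted butenolide, the silyl ethers and the acetal are inert.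

Step 18
Reactants: 22 13-{(4S,5R)-2,2-dimethyl-5-[(2R)-3-methyl-5-oxo-2,5-dihydrofuran-2-yl]-1,3-dioxolan-4-yl}-6α,8α,18-tris(triethylsilyloxy)-14,15-dinorlabd-13(16)-ene
Product: 23 CNP0301623.1, 13-{(1S,2R)-1,2-dihydroxy-2-[(2R)-3-methyl-5-oxo-2,5-dihydrofuran-2-yl]ethyl}-14,15-dinorlabd-13(16)-ene-6α,8α,18-triol
Conditions: 2 M aq. HCl, THF, rt
Reagents that add atoms: none
Why: Acid-catalysed hydrolysis removes the trans-acetonide and the three triethylsilyl ethers in one operation (global deprotection) under conditions expected to spare the tertiary alcohol, the allylic alcohol and the butenolide, and no stereocentre is affected.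

## Compound list

1 | (+)-larixol, (13S)-labda-8(17),14-diene-6α,13-diol | C=C[C@@](C)(O)CC[C@@H]1[C@@]2(C)CCCC(C)(C)[C@@H]2[C@@H](O)CC1=C | starting material
2 | 6α-hydroxy-14,15-dinorlabd-8(17)-en-13-one | CC(=O)CC[C@@H]1[C@@]2(C)CCCC(C)(C)[C@@H]2[C@@H](O)CC1=C | intermediate
3 | 8α,17-epoxy-6α-hydroxy-14,15-dinorlabdan-13-one | CC(=O)CC[C@@H]1[C@@]2(C)CCCC(C)(C)[C@@H]2[C@@H](O)C[C@]1(O3)C3 | intermediate
4 | 6α,18:8α,17-diepoxy-14,15-dinorlabdan-13-one | CC(=O)CC[C@@H]1[C@@]2(C)CCC[C@@](C)(CO3)[C@@H]2[C@@H]3C[C@]1(O4)C4 | intermediate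
5 | 8α,17-epoxy-13-oxo-14,15-dinorlabdan-18,6α-olide | CC(=O)CC[C@@H]1[C@@]2(C)CCC[C@@](C)(C(=O)O3)[C@@H]2[C@@H]3C[C@]1(O4)C4 | intermediate
6 | 8α,17-epoxy-13-(trifluoromethanesulfonyloxy)-14,15-dinorlabd-13(16)-en-18,6α-olide (enol triflate, not isolated) | C=C(OS(=O)(=O)C(F)(F)F)CC[C@@H]1[C@@]2(C)CCC[C@@](C)(C(=O)O3)[C@@H]2[C@@H]3C[C@]1(O4)C4 | intermediate
7 | 8α,17-epoxy-14,15-dinorlabd-13(16)-yn-18,6α-olide | C#CCC[C@@H]1[C@@]2(C)CCC[C@@](C)(C(=O)O3)[C@@H]2[C@@H]3C[C@]1(O4)C4 | intermediate
8 | 14,15-dinorlabd-13(16)-yne-6α,8α,18-triol | C#CCC[C@@H]1[C@@]2(C)CCC[C@@](C)(CO)[C@@H]2[C@@H](O)C[C@@]1(C)O | intermediate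
9 | 6α,8α,18-tris(triethylsilyloxy)-14,15-dinorlabd-13(16)-yne | C#CCC[C@@H]1[C@@]2(C)CCC[C@@](C)(CO[Si](CC)(CC)CC)[C@@H]2[C@@H](O[Si](CC)(CC)CC)C[C@@]1(C)O[Si](CC)(CC)CC | intermediate
10 | 13-(diisobutylalumanyl)-6α,8α,18-tris(triethylsilyloxy)-14,15-dinorlabd-13(16)-ene (alkenylalane, not isolated) | C=C([Al](CC(C)C)CC(C)C)CC[C@@H]1[C@@]2(C)CCC[C@@](C)(CO[Si](CC)(CC)CC)[C@@H]2[C@@H](O[Si](CC)(CC)CC)C[C@@]1(C)O[Si](CC)(CC)CC | intermediate
11 | 13-iodo-6α,8α,18-tris(triethylsilyloxy)-14,15-dinorlabd-13(16)-ene | C=C(I)CC[C@@H]1[C@@]2(C)CCC[C@@](C)(CO[Si](CC)(CC)CC)[C@@H]2[C@@H](O[Si](CC)(CC)CC)C[C@@]1(C)O[Si](CC)(CC)CC | intermediate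
12 | 4-methylfuran-2(5H)-one | CC1=CC(=O)OC1 | starting material
13 | tert-butyldimethyl[(4-methylfuran-2-yl)oxy]silane | Cc1coc(O[Si](C)(C)C(C)(C)C)c1 | intermediate
14 | (R)-2,2-dimethyl-1,3-dioxolane-4-carbaldehyde (2,3-O-isopropylidene-D-glyceraldehyde) | CC1(C)OC[C@@H](O1)C=O | starting material
15 | (5R)-5-{(S)-[(4R)-2,2-dimethyl-1,3-dioxolan-4-yl](hydroxy)methyl}-4-methylfuran-2(5H)-one (D-arabino) | CC1(C)OC[C@@H](O1)[C@@H](O)[C@@H]2OC(=O)C=C2C | intermediate
16 | (5R)-4-methyl-5-[(1R,2R)-1,2,3-trihydroxypropyl]furan-2(5H)-one | OC[C@@H](O)[C@@H](O)[C@@H]1OC(=O)C=C1C | intermediate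
17 | (5R)-5-[(1R,2R)-3-(tert-butyldimethylsilyloxy)-1,2-dihydroxypropyl]-4-methylfuran-2(5H)-one | CC(C)(C)[Si](C)(C)OC[C@@H](O)[C@@H](O)[C@@H]1OC(=O)C=C1C | intermediate
18 | (5R)-5-[(4S,5R)-5-{[(tert-butyldimethylsilyl)oxy]methyl}-2,2-dimethyl-1,3-dioxolan-4-yl]-4-methylfuran-2(5H)-one (cis-dioxolane) | CC(C)(C)[Si](C)(C)OC[C@H]1OC(C)(C)O[C@H]1[C@@H]2OC(=O)C=C2C | intermediate
19 | (5R)-5-[(4S,5R)-5-(hydroxymethyl)-2,2-dimethyl-1,3-dioxolan-4-yl]-4-methylfuran-2(5H)-one | OC[C@H]1OC(C)(C)O[C@H]1[C@@H]2OC(=O)C=C2C | intermediate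
20 | (4S,5S)-2,2-dimethyl-5-[(2R)-3-methyl-5-oxo-2,5-dihydrofuran-2-yl]-1,3-dioxolane-4-carboxylic acid (cis) | OC(=O)[C@H]1OC(C)(C)O[C@H]1[C@@H]2OC(=O)C=C2C | intermediate
21 | 1,3-dioxoisoindolin-2-yl (4S,5S)-2,2-dimethyl-5-[(2R)-3-methyl-5-oxo-2,5-dihydrofuran-2-yl]-1,3-dioxolane-4-carboxylate | O=C(ON1C(=O)c2ccccc2C1=O)[C@H]3OC(C)(C)O[C@H]3[C@@H]4OC(=O)C=C4C | intermediate
22 | 13-{(4S,5R)-2,2-dimethyl-5-[(2R)-3-methyl-5-oxo-2,5-dihydrofuran-2-yl]-1,3-dioxolan-4-yl}-6α,8α,18-tris(triethylsilyloxy)-14,15-dinorlabd-13(16)-ene (trans-dioxolane) | C=C(CC[C@@H]1[C@@]2(C)CCC[C@@](C)(CO[Si](CC)(CC)CC)[C@@H]2[C@@H](O[Si](CC)(CC)CC)C[C@@]1(C)O[Si](CC)(CC)CC)[C@@H]3OC(C)(C)O[C@H]3[C@@H]4OC(=O)C=C4C | intermediate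
23 | CNP0301623.1, 13-{(1S,2R)-1,2-dihydroxy-2-[(2R)-3-methyl-5-oxo-2,5-dihydrofuran-2-yl]ethyl}-14,15-dinorlabd-13(16)-ene-6α,8α,18-triol | C=C(CC[C@@H]1[C@@]2(C)CCC[C@@](C)(CO)[C@@H]2[C@@H](O)C[C@@]1(C)O)[C@H](O)[C@@H](O)[C@@H]1OC(=O)C=C1C | target

## Step count and risks

Total step count: 18. Longest linear sequence: 10 steps (steps 1–8, 17, 18; the other branch, steps 9–16, 17, 18, is equally long).

Steps most likely to fail:

1. Step 17 (key coupling). What may go wrong: loss of the dioxolanyl radical to hydrogen-atom abstraction or dimerisation, reductive dimerisation of the alkenyl iodide, or erosion of the anti (trans) selectivity in the radical capture. The fallback is a polar, chelation-controlled carbonyl addition that sets out from 15 and 11 and comes back to the route at 23. Alcohol 15 would be etherified with 4-methoxybenzyl trichloroacetimidate and catalytic La(OTf)3 to the 4-methoxybenzyl ether F1. H5IO6 in EtOAc would hydrolyse the terminal acetonide and cleave the resulting glycol in one operation to the α-alkoxy aldehyde F2. Iodide 11 would be converted by iodine–magnesium exchange (i-PrMgCl·LiCl, THF) into the alkenylmagnesium chloride F3, which would be added at −78 °C to F2 precomplexed with MgBr2·OEt2 in CH2Cl2. Attack on the five-membered magnesium chelate of the aldehyde oxygen and the ether oxygen (Cram chelate model), from the face of the α-hydrogen, should give the syn allylic alcohol F4. DDQ would remove the 4-methoxybenzyl group to give the diol F5, and 2 M aq. HCl in THF would then give 23.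

2. Step 4 (ether to lactone). What may go wrong: poor site selectivity of the RuO4 oxidation (attack at the C6 methine or at unactivated tertiary C–H bonds) or hydrolytic opening of the oxirane. The fallback introduces C18 oxygen at the aldehyde level by the Barton reaction; it sets out from 3, replaces steps 3 and 4 and comes back at 5. Alcohol 3 would be converted with NOCl in pyridine into the 6α-nitrite F6. Irradiation would generate the same alkoxyl radical, and hydrogen transfer from C18, recombination with NO and tautomerisation should give the 18-oxime F7. Deoximation with aq. TiCl3/NH4OAc would release the aldehyde, which closes onto the 6α-hydroxyl to give the lactol F8, and oxidation with Ag2CO3 on Celite would give lactone 5.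

3. Step 8 (Markovnikov hydroalumination and iodination). What may go wrong: incomplete α-regioselectivity of the Al–H addition, competing deprotonation of the alkyne C–H by the aluminium hydride, or over-reduction. The fallback is a haloboration that sets out from 9 and comes back at 11. 9-Iodo-9-borabicyclo[3.3.1]nonane (pentane, −20 °C) would add its B–I bond syn across the alkyne with iodine at the internal carbon to give the (Z)-2-iodoalkenylborane F9, and protodeboronation with acetic acid would give 11.

Further compounds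

F1 | step 17 | (5R)-5-{(S)-[(4R)-2,2-dimethyl-1,3-dioxolan-4-yl][(4-methoxybenzyl)oxy]methyl}-4-methylfuran-2(5H)-one | CC1(C)OC[C@@H](O1)[C@@H](OCc2ccc(OC)cc2)[C@@H]3OC(=O)C=C3C
F2 | step 17 | (2S)-2-[(4-methoxybenzyl)oxy]-2-[(2R)-3-methyl-5-oxo-2,5-dihydrofuran-2-yl]acetaldehyde | O=C[C@@H](OCc1ccc(OC)cc1)[C@@H]2OC(=O)C=C2C
F3 | step 17 | [6α,8α,18-tris(triethylsilyloxy)-14,15-dinorlabd-13(16)-en-13-yl]magnesium chloride | C=C([Mg]Cl)CC[C@@H]1[C@@]2(C)CCC[C@@](C)(CO[Si](CC)(CC)CC)[C@@H]2[C@@H](O[Si](CC)(CC)CC)C[C@@]1(C)O[Si](CC)(CC)CC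
F4 | step 17 | 13-{(1S,2R)-1-hydroxy-2-[(4-methoxybenzyl)oxy]-2-[(2R)-3-methyl-5-oxo-2,5-dihydrofuran-2-yl]ethyl}-6α,8α,18-tris(triethylsilyloxy)-14,15-dinorlabd-13(16)-ene | C=C(CC[C@@H]1[C@@]2(C)CCC[C@@](C)(CO[Si](CC)(CC)CC)[C@@H]2[C@@H](O[Si](CC)(CC)CC)C[C@@]1(C)O[Si](CC)(CC)CC)[C@H](O)[C@@H](OCc3ccc(OC)cc3)[C@@H]4OC(=O)C=C4C
F5 | step 17 | 13-{(1S,2R)-1,2-dihydroxy-2-[(2R)-3-methyl-5-oxo-2,5-dihydrofuran-2-yl]ethyl}-6α,8α,18-tris(triethylsilyloxy)-14,15-dinorlabd-13(16)-ene | C=C(CC[C@@H]1[C@@]2(C)CCC[C@@](C)(CO[Si](CC)(CC)CC)[C@@H]2[C@@H](O[Si](CC)(CC)CC)C[C@@]1(C)O[Si](CC)(CC)CC)[C@H](O)[C@@H](O)[C@@H]3OC(=O)C=C3C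
F6 | step 4 | 8α,17-epoxy-13-oxo-14,15-dinorlabdan-6α-yl nitrite | CC(=O)CC[C@@H]1[C@@]2(C)CCCC(C)(C)[C@@H]2[C@@H](ON=O)C[C@]1(O3)C3
F7 | step 4 | 8α,17-epoxy-6α-hydroxy-18-(hydroxyimino)-14,15-dinorlabdan-13-one | CC(=O)CC[C@@H]1[C@@]2(C)CCC[C@@](C)(C=NO)[C@@H]2[C@@H](O)C[C@]1(O3)C3
F8 | step 4 | 6α,18:8α,17-diepoxy-18-hydroxy-14,15-dinorlabdan-13-one (lactol, either C18 epimer) | CC(=O)CC[C@@H]1[C@@]2(C)CCC[C@@](C)(C(O)O3)[C@@H]2[C@@H]3C[C@]1(O4)C4
F9 | step 8 | 9-[(Z)-13-iodo-6α,8α,18-tris(triethylsilyloxy)-14,15-dinorlabd-13(16)-en-16-yl]-9-borabicyclo[3.3.1]nonane | I/C(CC[C@@H]1[C@@]2(C)CCC[C@@](C)(CO[Si](CC)(CC)CC)[C@@H]2[C@@H](O[Si](CC)(CC)CC)C[C@@]1(C)O[Si](CC)(CC)CC)=C\B3C4CCCC3CCC4
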